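**Retrosynthetic overview**

1. Oxolane numbering: O1, C2 (benzylic CH next to the carbinol carbon), C3 (C(CH3)OH), C4 (CHCH3), C5 (the other benzylic CH). Target ⇒ bis(benzyl ether) ⇒ hemiketal (C2–H by hydride onto a 2-aryl oxocarbenium ion) ⇒ aryllithium + 3-hydroxy-3,4-dimethyl-5-aryl-γ-butyrolactone.
2. Hydroxy lactone ⇒ α-methylene-γ-butyrolactone by Mukaiyama hydration (C3–O trans to 4-CH3; the CH2 becomes 3-CH3).
3. α-Methylene lactone ⇒ O-benzylvanillin + methyl (Z)-2-(pinacolborylmethyl)but-2-enoate: enantioselective allylboration (C4–C5) and lactonisation (O1–C2) in one operation. This closes the only non-aromatic ring; both arene rings are bought.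
4. Enabling feature: C2 carries only O1, an aryl group and H, so it can be carried as an acyl carbon. With the geminal CH3/OH of C3 masked as exocyclic C3=CH2, ring O1–C2–C3–C4–C5 is an α-methylene-γ-butyrolactone, and its trans 4-CH3/5-aryl pair is the retron of an anti crotyl transfer to an aryl aldehyde.

Key step: step 2

Assumption: the binaphthyl phosphoric acid is taken to induce in the same sense with the ester-substituted crotylboronate as with simple allyl- and crotylboronates (S acid → Si face of the aldehyde); if the sense is found reversed, the R acid is used and nothing else changes.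

**Route**

Step 1
Reactants: 1 methyl but-2-ynoate; 2 2-(iodomethyl)-4,4,5,5-tetramethyl-1,3,2-dioxaborolane
Product: 4 methyl (2Z)-2-[(4,4,5,5-tetramethyl-1,3,2-dioxaborolan-2-yl)methyl]but-2-enoate, via alkenylalane 3 (not isolated)
Conditions: i-Bu2AlH, HMPA, THF, 0 °C; then 2, 0 °C → rt
Reagents that add atoms: none
Why: Conjugate hydroalumination–α-alkylation of an alkynoate: syn addition of Al–H puts aluminium on C2 and H on C3, and the alkenylalane (or its allenolate) should be alkylated at C2 on the side of the C3–H, so the methyl group ends trans to CH2B and cis to the ester, the geometry that step 2 converts into the anti relationship.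

Step 2
Reactants: 4 methyl (2Z)-2-[(4,4,5,5-tetramethyl-1,3,2-dioxaborolan-2-yl)methyl]but-2-enoate; 5 4-(benzyloxy)-3-methoxybenzaldehyde
Product: 7 (4S,5S)-5-[4-(benzyloxy)-3-methoxyphenyl]-4-methyl-3-methylideneoxolan-2-one, via borate ester 6 (not isolated)
Conditions: (S)-TRIP [(S)-3,3′-bis(2,4,6-triisopropylphenyl)-1,1′-binaphthyl-2,2′-diyl hydrogen phosphate] (10 mol %), 4 Å MS, toluene, 0 °C → rt; then TsOH·H2O (10 mol %), rt
Reagents that add atoms: none
Why: The phosphoric acid hydrogen-bonds to a dioxaborolane oxygen of 4 and to the formyl hydrogen, and the aldehyde is allylated through a closed chair six-membered transition state in which the CH(CH3) carbon of 4 bonds to the formyl carbon while boron moves to oxygen (C4–C5 bond); the boron-bound oxygen O1 of 6 then attacks the neighbouring ester carbonyl and methoxide passes to boron (O1–C2 bond), the added TsOH completing this closure. The closest known reaction type is the Brønsted acid-catalysed tandem allylboration–lactonisation of aldehydes with 2-(alkoxycarbonyl)allylboronates, in its binaphthyl phosphoric acid-catalysed enantioselective form. The lactone ring closes by 5-exo-trig acyl substitution. C5 is set by the catalyst (attack on the Si face of the aldehyde), and C4 by the double-bond geometry of 4: the methyl group trans to CH2B and the aryl group both sit pseudo-equatorially in the chair, which should give the anti adduct and hence the 4,5-trans lactone. The step needs γ-regioselectivity (inherent in the cyclic transition state), anti diastereoselectivity (secured by the geometric purity of 4 and backed by the trans lactone being the more stable one, should the electron-rich benzylic C5–O bond ionise during closure) and enantioselectivity (secured by the catalyst).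

Step 3
Reactants: 7 (4S,5S)-5-[4-(benzyloxy)-3-methoxyphenyl]-4-methyl-3-methylideneoxolan-2-one
Product: 9 (3S,4R,5S)-5-[4-(benzyloxy)-3-methoxyphenyl]-3-hydroxy-3,4-dimethyloxolan-2-one, via hydroperoxide 8 (not isolated)
Conditions: Mn(dpm)3 [tris(2,2,6,6-tetramethylheptane-3,5-dionato)manganese, trivalent manganese] (cat.), PhSiH3, O2 (1 atm), i-PrOH/CH2Cl2, 0 °C; then P(OEt)3, rt
Reagents that add atoms: dioxygen, O=O
Why: Mukaiyama hydration: hydrogen-atom transfer to the terminal CH2 gives the planar tertiary α-acyl radical at C3, which should be captured by O2 on the ring face opposite the adjacent 4-methyl group (1,2-induction in the five-membered ring), so the new C3–O bond is trans to 4-CH3 and the new 3-CH3 cis to it; P(OEt)3 reduces the hydroperoxide.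

Step 4
Reactants: 9 (3S,4R,5S)-5-[4-(benzyloxy)-3-methoxyphenyl]-3-hydroxy-3,4-dimethyloxolan-2-one; 10 1-(benzyloxy)-4-bromo-2-methoxybenzene
Product: 12 (3S,4R,5S)-2,5-bis[4-(benzyloxy)-3-methoxyphenyl]-3,4-dimethyloxolane-2,3-diol, via aryllithium 11 (not isolated)
Conditions: 10 (2.6 equiv), n-BuLi (2.5 equiv), THF, −78 °C; then 9, −78 °C; aq. NH4Cl
Reagents that add atoms: none
Why: Bromine–lithium exchange followed by addition of the aryllithium to the lactone carbonyl: the first equivalent deprotonates the tertiary hydroxyl, and the tetrahedral lithium hemiketal alkoxide is stable at −78 °C, which should prevent a second addition; C3 is quaternary, so no stereocentre of 9 can be lost by enolisation, and the new hemiketal centre (anomer mixture) is erased in step 5.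

Step 5
Reactants: 12 (3S,4R,5S)-2,5-bis[4-(benzyloxy)-3-methoxyphenyl]-3,4-dimethyloxolane-2,3-diol
Product: 14 (2R,3S,4R,5S)-2,5-bis[4-(benzyloxy)-3-methoxyphenyl]-3,4-dimethyloxolan-3-ol, via oxocarbenium ion 13 (not isolated)
Conditions: Et3SiH, BF3·OEt2, CH2Cl2, −78 °C
Reagents that add atoms: none
Why: Ionic reduction of a cyclic hemiketal: BF3 ionises C2–OH to the aryl-conjugated five-membered oxocarbenium ion, and the silane should deliver hydride to C2 from the face of the small 3-hydroxyl, opposite the 3- and 4-methyl groups (inside attack on the envelope with the C3–O bond pseudo-equatorial), which places 2-H cis to 3-OH and the 2-aryl group cis to both methyls and trans to the 5-aryl group; C3 is quaternary, so no enol ether can form.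

Step 6
Reactants: 14 (2R,3S,4R,5S)-2,5-bis[4-(benzyloxy)-3-methoxyphenyl]-3,4-dimethyloxolan-3-ol
Product: 15 (2R,3S,4R,5S)-2,5-bis(4-hydroxy-3-methoxyphenyl)-3,4-dimethyloxolan-3-ol
Conditions: H2 (1 atm), Pd/C, EtOAc/EtOH, rt
Reagents that add atoms: none
Why: Hydrogenolysis of the two aryl benzyl ethers over palladium on carbon; the cyclic dibenzylic ether and the tertiary alcohol are expected to survive at ambient pressure if the reaction is stopped after uptake of two equivalents of hydrogen, and no stereocentre is touched.

**Compound list**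

1 | methyl but-2-ynoate | CC#CC(=O)OC | starting material
2 | 2-(iodomethyl)-4,4,5,5-tetramethyl-1,3,2-dioxaborolane | CC1(C)OB(CI)OC1(C)C | starting material
3 | methyl (2E)-2-[bis(2-methylpropyl)alumanyl]but-2-enoate (not isolated) | C/C=C(/[Al](CC(C)C)CC(C)C)C(=O)OC | intermediate
4 | methyl (2Z)-2-[(4,4,5,5-tetramethyl-1,3,2-dioxaborolan-2-yl)methyl]but-2-enoate | C/C=C(/CB1OC(C)(C)C(C)(C)O1)C(=O)OC | intermediate
5 | 4-(benzyloxy)-3-methoxybenzaldehyde | COc1cc(C=O)ccc1OCc1ccccc1 | starting material
6 | methyl (3S,4S)-4-[4-(benzyloxy)-3-methoxyphenyl]-3-methyl-2-methylidene-4-[(4,4,5,5-tetramethyl-1,3,2-dioxaborolan-2-yl)oxy]butanoate (not isolated) | COc1cc([C@@H](OB3OC(C)(C)C(C)(C)O3)[C@@H](C)C(=C)C(=O)OC)ccc1OCc1ccccc1 | intermediate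
7 | (4S,5S)-5-[4-(benzyloxy)-3-methoxyphenyl]-4-methyl-3-methylideneoxolan-2-one | COc1cc([C@H]2OC(=O)C(=C)[C@@H]2C)ccc1OCc1ccccc1 | intermediate
8 | (3S,4R,5S)-5-[4-(benzyloxy)-3-methoxyphenyl]-3-hydroperoxy-3,4-dimethyloxolan-2-one (not isolated) | COc1cc([C@H]2OC(=O)[C@@](C)(OO)[C@@H]2C)ccc1OCc1ccccc1 | intermediate
9 | (3S,4R,5S)-5-[4-(benzyloxy)-3-methoxyphenyl]-3-hydroxy-3,4-dimethyloxolan-2-one | COc1cc([C@H]2OC(=O)[C@@](C)(O)[C@@H]2C)ccc1OCc1ccccc1 | intermediate
10 | 1-(benzyloxy)-4-bromo-2-methoxybenzene | COc1cc(Br)ccc1OCc1ccccc1 | starting material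
11 | [4-(benzyloxy)-3-methoxyphenyl]lithium (not isolated) | [Li]c1ccc(OCc2ccccc2)c(OC)c1 | intermediate
12 | (3S,4R,5S)-2,5-bis[4-(benzyloxy)-3-methoxyphenyl]-3,4-dimethyloxolane-2,3-diol (anomer mixture at C2, in equilibrium with the open hydroxy ketone) | COc1cc([C@H]2OC(O)(c3ccc(OCc4ccccc4)c(OC)c3)[C@@](C)(O)[C@@H]2C)ccc1OCc1ccccc1 | intermediate
13 | (3S,4R,5S)-2,5-bis[4-(benzyloxy)-3-methoxyphenyl]-3-hydroxy-3,4-dimethyl-4,5-dihydro-3H-furan-1-ium (not isolated) | COc1cc([C@H]2[O+]=C(c3ccc(OCc4ccccc4)c(OC)c3)[C@@](C)(O)[C@@H]2C)ccc1OCc1ccccc1 | intermediate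
14 | (2R,3S,4R,5S)-2,5-bis[4-(benzyloxy)-3-methoxyphenyl]-3,4-dimethyloxolan-3-ol | COc1cc([C@H]2O[C@H](c3ccc(OCc4ccccc4)c(OC)c3)[C@@](C)(O)[C@@H]2C)ccc1OCc1ccccc1 | intermediate
15 | (2R,3S,4R,5S)-2,5-bis(4-hydroxy-3-methoxyphenyl)-3,4-dimethyloxolan-3-ol | COc1cc([C@H]2O[C@H](c3ccc(O)c(OC)c3)[C@@](C)(O)[C@@H]2C)ccc1O | target

**Step count and risks**

Total step count: 6. Longest linear sequence: 6 steps (1 → 4 → 7 → 9 → 12 → 14 → 15).

Steps most likely to fail:

1. Step 2. The ester-bearing boronate is a weak allyl donor, so the allyl transfer may be slow and the enantiofacial control may erode; acid may also ionise the electron-rich benzylic borate before closure. Fallback, setting out from 5 and coming back at 7: (R)-but-3-yn-2-yl methanesulfonate F1 (from commercial (R)-but-3-yn-2-ol, MsCl, Et3N) is converted with Pd(OAc)2/PPh3 (cat.) and Et2Zn in THF at −20 °C into a chiral allenylzinc reagent (anti displacement of the sulfonate by zerovalent palladium, then transmetalation). This adds to 5 through a cyclic SE2′ transition state and should give the anti homopropargylic alcohol (1S,2S)-1-[4-(benzyloxy)-3-methoxyphenyl]-2-methylbut-3-yn-1-ol F2. Palladium-catalysed cyclocarbonylation of F2 (PdCl2, SnCl2, PPh3, CO, MeCN, 75 °C) closes the α-methylene lactone 7.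

2. Step 3. The small O2 molecule may discriminate poorly between the two faces of the planar C3 radical, and simple conjugate reduction may compete. Fallback, setting out from 7 and coming back at 9: conjugate reduction with LiBH(s-Bu)3 (THF, −78 °C, then NH4Cl) gives (3RS,4S,5S)-5-[4-(benzyloxy)-3-methoxyphenyl]-3,4-dimethyloxolan-2-one F3, whose C3 configuration is irrelevant. Its potassium enolate (KN(SiMe3)2, THF, −78 °C) is hydroxylated with the bulky 2-(phenylsulfonyl)-3-phenyloxaziridine, which should attack the face opposite the 4-methyl group and give 9.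

3. Step 5. Facial control in the hydride delivery may be lost with the free tertiary hydroxyl bound to BF3, the second benzylic C–O bond (C5) may ionise with epimerisation, or a methyl group may shift from C3 to the oxocarbenium carbon. Fallback, setting out from 12 and coming back at 14: Zn(BH4)2 (Et2O, −20 °C) reduces the open hydroxy ketone tautomer of 12 under chelation by the 3-hydroxyl, with hydride entering on the side of the 3-methyl group, to give (1R,2S,3R,4S)-1,4-bis[4-(benzyloxy)-3-methoxyphenyl]-2,3-dimethylbutane-1,2,4-triol F4, which already has the C2 configuration of the target. MsCl/Et3N (CH2Cl2, 0 °C → rt) then sulfonylates the less hindered benzylic hydroxyl (the one next to CHCH3). Its ionisation and capture by the other benzylic oxygen, trans to the neighbouring methyl group, should close the ring to 14.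

**Further compounds**

F1 | step 2 | (R)-but-3-yn-2-yl methanesulfonate | C[C@@H](OS(C)(=O)=O)C#C
F2 | step 2 | (1S,2S)-1-[4-(benzyloxy)-3-methoxyphenyl]-2-methylbut-3-yn-1-ol | COc1cc([C@@H](O)[C@@H](C)C#C)ccc1OCc1ccccc1
F3 | step 3 | (3RS,4S,5S)-5-[4-(benzyloxy)-3-methoxyphenyl]-3,4-dimethyloxolan-2-one | COc1cc([C@H]2OC(=O)C(C)[C@@H]2C)ccc1OCc1ccccc1
F4 | step 5 | (1R,2S,3R,4S)-1,4-bis[4-(benzyloxy)-3-methoxyphenyl]-2,3-dimethylbutane-1,2,4-triol | COc1cc([C@@H](O)[C@@H](C)[C@](C)(O)[C@H](O)c2ccc(OCc3ccccc3)c(OC)c2)ccc1OCc1ccccc1
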